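**Plan**

1. Retrosynthesis: the C5–Cα bond of the acrylic acid is cut first, so that C5 carries nitrogen as a diazonium precursor. The dihydrofuran ring is then cut at O1–C2 and at C3a–C3.
2. This leaves ring A as 2-methoxy-1,4-benzoquinone 4-(sulfonylimide) and the rest as the silyl ether of (E)-sinapyl alcohol. Two features allow it: O1 (on C7a) and C5 are para on the benzofuran benzene ring, so ring A can enter at the quinone level with C5 as an acid-activated C=N; and the 4-OH of the syringyl ring is para to C2, so the alkene is a push-pull styrene whose adduct is a p-quinone methide at C2.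
3. Forward: both benzene rings are bought. The quinone monoimide (2 steps) and the silylated alkene (1 step) are joined in a chiral phosphoric acid catalysed formal (3+2) cycloaddition that makes C3a–C3, then O1–C2, so the dihydrofuran ring is built last.
4. Helpers out: fluoride removes the 2-(trimethylsilyl)ethanesulfonyl (SES) group and the TBS ether. The nitrogen leaves as N2 in a diazotisation/Heck–Matsuda reaction with acrylic acid, which joins the side chain.
5. Stereochemistry: C3 comes from the chiral acid in the C–C bond formation. C2 is set trans to it by the ring closure on the quinone methide (substrate control, also the more stable isomer). The (E)-alkene comes from syn insertion and syn β-hydride elimination.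

Key step: step 4

Assumption: the sense of induction of the phosphoric acid is assigned by analysis of 8 and the antipode that leads to (2S,3R) is the one used, written below as (R); compounds 1 and 4 and SESCl are taken as purchasable.

**Route**

Step 1
Reactants: 1 4-amino-2-methoxyphenol
Product: 2 N-(4-hydroxy-3-methoxyphenyl)-2-(trimethylsilyl)ethanesulfonamide
Conditions: SESCl (1.05 equiv), pyridine, CH2Cl2, 0 °C to rt
Reagents that add atoms: 2-(trimethylsilyl)ethanesulfonyl chloride (SESCl), C[Si](C)(C)CCS(=O)(=O)Cl
Why: N-Sulfonylation (sulfonamide formation): the aniline nitrogen is far more nucleophilic than the phenol oxygen towards the sulfonyl chloride in pyridine, so the phenol should stay free; no stereocentre is formed.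

Step 2
Reactants: 2 N-(4-hydroxy-3-methoxyphenyl)-2-(trimethylsilyl)ethanesulfonamide
Product: 3 N-(3-methoxy-4-oxocyclohexa-2,5-dien-1-ylidene)-2-(trimethylsilyl)ethanesulfonamide (2-methoxy-1,4-benzoquinone 4-SES-imide; quinone numbering C1=O, C2–OMe, C4=N)
Conditions: PhI(OAc)2 (1.05 equiv), CH2Cl2, 0 °C to rt
Reagents that add atoms: none
Why: Oxidative dearomatisation of a 4-sulfonamidophenol with PhI(OAc)2, the standard entry to N-sulfonyl quinone monoimides, should take 2 to the quinoid level in an aprotic solvent in which no ketal can form; no stereocentre is formed.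

Step 3
Reactants: 4 (E)-sinapyl alcohol, 4-[(E)-3-hydroxyprop-1-enyl]-2,6-dimethoxyphenol
Product: 6 4-[(E)-3-(tert-butyldimethylsilyloxy)prop-1-enyl]-2,6-dimethoxyphenol, via bis-silyl ether 5 (not isolated)
Conditions: TBSCl (2.4 equiv), imidazole, DMF, rt; then K2CO3 (0.3 equiv), MeOH, rt
Reagents that add atoms: tert-butyldimethylsilyl chloride (TBSCl), CC(C)(C)[Si](C)(C)Cl
Why: Silyl ether formation followed by chemoselective methanolysis: both hydroxyl groups are silylated, and the aryl silyl ether, whose phenoxide is the far better leaving group, is then cleaved by carbonate in methanol while the allylic TBS ether and the (E)-alkene should stay intact.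

Step 4
Reactants: 3 2-methoxy-1,4-benzoquinone 4-SES-imide; 6 4-[(E)-3-(tert-butyldimethylsilyloxy)prop-1-enyl]-2,6-dimethoxyphenol
Product: 8 N-[(2S,3R)-3-[(tert-butyldimethylsilyloxy)methyl]-2-(4-hydroxy-3,5-dimethoxyphenyl)-7-methoxy-2,3-dihydro-1-benzofuran-5-yl]-2-(trimethylsilyl)ethanesulfonamide, via quinone methide adduct 7 (not isolated)
Conditions: 3 (1.0 equiv), 6 (1.2 equiv), (R)-3,3'-bis(2,4,6-triisopropylphenyl)-1,1'-binaphthyl-2,2'-diyl hydrogen phosphate (10 mol%), 4 Å molecular sieves, toluene, −20 °C
Reagents that add atoms: none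
Why: The phosphoric acid holds both partners in one chiral hydrogen-bonded complex (P=O to the phenolic OH of 6, P–OH to the sulfonylimide of 3), the nucleophilic alkene carbon next to CH2OTBS adds to C6 of the quinoid ring (the unsubstituted carbon β to the activated C=N and next to the C=O), and tautomerisation of ring A to the aminophenol leaves the p-quinone methide 7. O1 then adds to the methide carbon in a 5-exo-trig oxa-Michael closure that forms the dihydrofuran ring and restores the syringyl phenol. The closest known reaction type is the chiral phosphoric acid catalysed formal (3+2) cycloaddition of N-sulfonyl quinone monoimides with hydroxystyrenes and other electron-rich alkenes, together with its BF3-promoted racemic form on 2-methoxyquinone monoimides and propenylarenes. C3 is set in the C–C bond formation by the catalyst (facial selection inside the hydrogen-bond pocket), and C2 is set by the substrate, because O1 adds to the methide face anti to the CH2OTBS group on C3 and the trans ring is also the more stable one, so that acid-induced reversible opening can only reinforce it. The step needs attack at C6 and not at C5 or C2, which the imide nitrogen (the basic site that the acid activates) and the methoxy group on C2 (a deactivated, blocked vinylogous imidate carbon) secure, and it needs C- and not O-alkylation of 6, which the two methoxy groups beside the phenol secure.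

Step 5
Reactants: 8 the cycloadduct from step 4
Product: 9 4-[(2S,3R)-5-amino-3-(hydroxymethyl)-7-methoxy-2,3-dihydro-1-benzofuran-2-yl]-2,6-dimethoxyphenol
Conditions: Bu4NF (5 equiv), THF, 50 °C; aqueous work-up
Reagents that add atoms: none
Why: Fluoride-induced desilylation and β-elimination (SES cleavage): attack of fluoride on the Me3Si group fragments the sulfonamide into Me3SiF, ethene, SO2 and the aniline, the TBS ether falls in the same operation, and since no bond to C2 or C3 is broken both stereocentres should be kept.

Step 6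
Reactants: 9 the aminophenol from step 5; 10 acrylic acid
Product: 12 (E)-3-[(2S,3R)-2-(4-hydroxy-3,5-dimethoxyphenyl)-3-(hydroxymethyl)-7-methoxy-2,3-dihydro-1-benzofuran-5-yl]prop-2-enoic acid, via arenediazonium tetrafluoroborate 11 (not isolated)
Conditions: tBuONO (1.2 equiv), HBF4 (48% aq, 1.5 equiv), MeCN, 0 °C; then 10 (3 equiv), Pd(OAc)2 (5 mol%), rt
Reagents that add atoms: none
Why: Diazotisation followed by Heck–Matsuda reaction: zerovalent palladium formed in situ adds into the C5–N2+ bond with loss of N2, and syn-carbopalladation of acrylic acid followed by syn β-hydride elimination should give the (E)-acrylic acid without base, conditions under which the phenol, the alcohol, the acid and both stereocentres should be left alone.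

**Compound list**

1 | 4-amino-2-methoxyphenol | COc1cc(N)ccc1O | starting material
2 | N-(4-hydroxy-3-methoxyphenyl)-2-(trimethylsilyl)ethanesulfonamide | COc1cc(NS(=O)(=O)CC[Si](C)(C)C)ccc1O | intermediate
3 | N-(3-methoxy-4-oxocyclohexa-2,5-dien-1-ylidene)-2-(trimethylsilyl)ethanesulfonamide | COC1=CC(=NS(=O)(=O)CC[Si](C)(C)C)C=CC1=O | intermediate
4 | (E)-sinapyl alcohol | COc1cc(/C=C/CO)cc(OC)c1O | starting material
5 | (E)-sinapyl alcohol bis(tert-butyldimethylsilyl) ether | COc1cc(/C=C/CO[Si](C)(C)C(C)(C)C)cc(OC)c1O[Si](C)(C)C(C)(C)C | intermediate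
6 | 4-[(E)-3-(tert-butyldimethylsilyloxy)prop-1-enyl]-2,6-dimethoxyphenol | COc1cc(/C=C/CO[Si](C)(C)C(C)(C)C)cc(OC)c1O | intermediate
7 | p-quinone methide adduct (open chain, C3 centre set, ring A as aminophenol) | COC1=CC(=C[C@@H](CO[Si](C)(C)C(C)(C)C)c2cc(NS(=O)(=O)CC[Si](C)(C)C)cc(OC)c2O)C=C(OC)C1=O | intermediate
8 | N-[(2S,3R)-3-[(tert-butyldimethylsilyloxy)methyl]-2-(4-hydroxy-3,5-dimethoxyphenyl)-7-methoxy-2,3-dihydro-1-benzofuran-5-yl]-2-(trimethylsilyl)ethanesulfonamide | COc1cc([C@H]2Oc3c(OC)cc(NS(=O)(=O)CC[Si](C)(C)C)cc3[C@@H]2CO[Si](C)(C)C(C)(C)C)cc(OC)c1O | intermediate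
9 | 4-[(2S,3R)-5-amino-3-(hydroxymethyl)-7-methoxy-2,3-dihydro-1-benzofuran-2-yl]-2,6-dimethoxyphenol | COc1cc([C@H]2Oc3c(OC)cc(N)cc3[C@@H]2CO)cc(OC)c1O | intermediate
10 | acrylic acid | C=CC(=O)O | starting material
11 | (2S,3R)-2-(4-hydroxy-3,5-dimethoxyphenyl)-3-(hydroxymethyl)-7-methoxy-2,3-dihydro-1-benzofuran-5-diazonium tetrafluoroborate | COc1cc([C@H]2Oc3c(OC)cc([N+]#N)cc3[C@@H]2CO)cc(OC)c1O.F[B-](F)(F)F | intermediate
12 | (E)-3-[(2S,3R)-2-(4-hydroxy-3,5-dimethoxyphenyl)-3-(hydroxymethyl)-7-methoxy-2,3-dihydro-1-benzofuran-5-yl]prop-2-enoic acid | COc1cc([C@H]2Oc3c(OC)cc(/C=C/C(=O)O)cc3[C@@H]2CO)cc(OC)c1O | target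

**Step count and risks**

Total step count: 6. Longest linear sequence: 5 steps (steps 1, 2, 4, 5, 6).

Steps most likely to fail:

- **Step 4.** Facial discrimination may be poor, because the phenolic OH of 6 sits between two methoxy groups and may bind the catalyst only loosely. The acid may also ionise the allylic silyl ether before the C–C bond forms. Fallback, from 3 and the bis-silyl ether 5 (isolated before the methanolysis of step 3), coming back at 9: BF3·OEt2 in CH2Cl2 at −78 °C, the achiral Lewis acid form of the cycloaddition that needs no free phenol, should give the racemic trans cycloadduct F1. Bu4NF as in step 5 should strip all three silicon groups and give the racemic aminophenol F2. The antipodes are then parted by crystallisation of the aniline salt with O,O'-dibenzoyl-L-tartaric acid or by preparative chromatography on a chiral phase; the (2S,3R) antipode is 9.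

- **Step 5.** Fluoride may be used up in deprotonating the acidic sulfonamide N–H, so that the fragmentation stalls. At the temperature then needed, the phenoxide may open the dihydrofuran by retro-oxa-Michael reaction. Fallback, from 8, coming back at 9: Boc2O (2.5 equiv), Et3N and catalytic DMAP in CH2Cl2 should give the N-Boc sulfonamide aryl carbonate F3, which has neither an acidic N–H nor a free phenol. Bu4NF in THF at 0 °C to rt should then cleave the activated SES group and the TBS ether to the N-Boc aniline aryl carbonate F4. CF3CO2H with Et3SiH in CH2Cl2 at 0 °C removes both Boc groups and gives 9.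

- **Step 6.** The electron-rich aminophenol may be oxidised or undergo azo coupling during diazotisation, and the diazonium salt may decompose before the palladium step takes it up. Fallback, from 9, coming back at 12: the diazonium salt 11, made as in step 6, is quenched with aqueous KI (iodo-dediazoniation) to give the isolable aryl iodide F5. A Mizoroki–Heck reaction with acrylic acid 10 (Pd(OAc)2, P(o-tol)3, Et3N, MeCN, 70 °C) should then give 12.

**Further compounds**

F1 | step 4 | racemic trans N-[3-[(tert-butyldimethylsilyloxy)methyl]-2-[4-(tert-butyldimethylsilyloxy)-3,5-dimethoxyphenyl]-7-methoxy-2,3-dihydro-1-benzofuran-5-yl]-2-(trimethylsilyl)ethanesulfonamide (both antipodes) | COc1cc([C@H]2Oc3c(OC)cc(NS(=O)(=O)CC[Si](C)(C)C)cc3[C@@H]2CO[Si](C)(C)C(C)(C)C)cc(OC)c1O[Si](C)(C)C(C)(C)C.COc1cc([C@@H]2Oc3c(OC)cc(NS(=O)(=O)CC[Si](C)(C)C)cc3[C@H]2CO[Si](C)(C)C(C)(C)C)cc(OC)c1O[Si](C)(C)C(C)(C)C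
F2 | step 4 | racemic trans 4-[5-amino-3-(hydroxymethyl)-7-methoxy-2,3-dihydro-1-benzofuran-2-yl]-2,6-dimethoxyphenol (both antipodes) | COc1cc([C@H]2Oc3c(OC)cc(N)cc3[C@@H]2CO)cc(OC)c1O.COc1cc([C@@H]2Oc3c(OC)cc(N)cc3[C@H]2CO)cc(OC)c1O
F3 | step 5 | tert-butyl N-[(2S,3R)-2-[4-(tert-butoxycarbonyloxy)-3,5-dimethoxyphenyl]-3-[(tert-butyldimethylsilyloxy)methyl]-7-methoxy-2,3-dihydro-1-benzofuran-5-yl]-N-[2-(trimethylsilyl)ethylsulfonyl]carbamate | COc1cc([C@H]2Oc3c(OC)cc(N(C(=O)OC(C)(C)C)S(=O)(=O)CC[Si](C)(C)C)cc3[C@@H]2CO[Si](C)(C)C(C)(C)C)cc(OC)c1OC(=O)OC(C)(C)C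
F4 | step 5 | tert-butyl N-[(2S,3R)-2-[4-(tert-butoxycarbonyloxy)-3,5-dimethoxyphenyl]-3-(hydroxymethyl)-7-methoxy-2,3-dihydro-1-benzofuran-5-yl]carbamate | COc1cc([C@H]2Oc3c(OC)cc(NC(=O)OC(C)(C)C)cc3[C@@H]2CO)cc(OC)c1OC(=O)OC(C)(C)C
F5 | step 6 | 4-[(2S,3R)-3-(hydroxymethyl)-5-iodo-7-methoxy-2,3-dihydro-1-benzofuran-2-yl]-2,6-dimethoxyphenol | COc1cc([C@H]2Oc3c(OC)cc(I)cc3[C@@H]2CO)cc(OC)c1O
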